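All runs come from a simulation for substances that don't exist, noise included.

In a one-step world, where substrate passes by first-order paths to each product, the share of target doesn't depend on concentration, so cedar, at twice the concentration of the blue run, would repeat blue's 12.6%, pooled from its last two readings.

| flask | substrate | first nucleophile | second nucleophile | temperature | remark | time |
|---|---|---|---|---|---|---|
| blue | 0.025 M | 1 equiv | 1 equiv | 50 °C | run made earlier |  |
| cedar | 0.050 M | 1.00 equiv | 1.00 equiv | 50 °C |  | 40 min |
| alder | 0.050 M | 1.00 equiv | 1.00 equiv | 20 °C |  | 40 min |
| birch | 0.050 M | 1.00 equiv | 1.00 equiv | −10 °C |  | 40 min |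

blue run (percent of the substrate charged)

| time / min | target / % | other capture product / % | solvolysis product / % |
|---|---|---|---|
| 0.667 | 7 | 7 | 22 |
| 1.33 | 7 | 13 | 36 |
| 2.50 | 12 | 19 | 56 |
| 4.00 | 13 | 14 | 60 |
| 8.00 | 10 | 21 | 65 |

(scatter of a reading: 2 percentage points)

- the earlier runs were read with a standard deviation of 2 percentage points
- the earlier runs do not show what temperature does; that part of a forecast is a guess

- which flask leads in share of target in all that became target or other capture product or solvolysis product or isomer of the product ("all alike" within 1.5 percentage points) (cedar / alder / birch / all alike)
- share of target in all that became target or other capture product or solvolysis product or isomer of the product, cedar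
- share of target in all that became target or other capture product or solvolysis product or isomer of the product, alder
- share of target in all that became target or other capture product or solvolysis product or isomer of the product, birch

Suppose instead that target forms when something meets the first nucleophile, while solvolysis product needs no partner. Then target per solvolysis product, divided by the mean first nucleophile present, should hold steady at one temperature, and I call this the capture number 7.81 M⁻¹, a selectivity factor, read here from blue with its scatter. You can reckon cedar in two rounds. With the full charge of first nucleophile, target per solvolysis product is 0.390, and other capture product, scaled the same way, is 0.560, so the share is 20.0%. Putting that share back, with each target taking one first nucleophile, gives 18.4%, which is my number for cedar.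

Now turn the question round: for cedar to fall back to blue's share, about a third of its target would have to go within 40 min. The hint of such a loss that I can see is blue's drop of 3 percentage points between two readings, each with a scatter of 2 points, so I don't reckon with it. The earlier runs do not show what temperature does, so I hold no number for alder or birch.

The forecast, which parts from my cedar figure, names birch and gives 9%, 17% and 19% for cedar, alder and birch, reasoning that a slow loss “could drain target substantially”.

The flask that leads is alder, with a share of target of 19.9% in cedar, 27.1% in alder and 19.2% in birch.

    substrate → intermediate (k = 3.50 × 10⁻⁴ s⁻¹, Ea = 91.0 kJ mol⁻¹)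
    first nucleophile + intermediate → target (k = 2.80 M⁻¹ s⁻¹, Ea = 51.0 kJ mol⁻¹)
    second nucleophile + intermediate → other capture product (k = 7.50 M⁻¹ s⁻¹, Ea = 40.0 kJ mol⁻¹)
    intermediate → solvolysis product (k = 0.170 s⁻¹, Ea = 64.0 kJ mol⁻¹)
    2 second nucleophile → self-condensation product (k = 0.0190 M⁻¹ s⁻¹, Ea = 46.0 kJ mol⁻¹)
    target ⇌ isomer of the product (K = 0.500, k = 9.60 × 10⁻⁵ s⁻¹, Ea = 100 kJ mol⁻¹, ΔH = −28.0 kJ mol⁻¹)
    (constants at 20 °C)

In cedar, target stands at 19.9% after 20.0 min and at 19.9% after 40.0 min, and a tenfold time leaves the share unmoved. Cedar's own capture number, taken with its mean first nucleophile and with the 3.43% of isomer of the product left out of it, is 8.51 M⁻¹. Birch, at −10 °C, gives 30.2 M⁻¹, and its neighbour, charged with 1.70 equiv of first nucleophile, gives 30.2 M⁻¹.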